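**Retrosynthetic overview**

1. Labels: C1 ester-bearing CH, C2 CH2, C3 methyl-bearing alkene carbon, C4 alkene CH, C5 ketone carbon, C6 methyl-bearing fusion carbon, C7/C8 CH2, C9 carbinol carbon carrying isopropyl, C10 fusion CH; ring A = seven-membered (C1–C6, C10), ring B = five-membered (C6–C10). The plan rests on one feature: in ring A, C4 is a bare CH between the C5 carbonyl and the methyl-substituted C3, and the other neighbour of C5, C6, is quaternary, so deleting C4 leaves a 2-methylcyclohexanone whose only possible enol ether is C5=C3.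
2. Last disconnection: the O-1 vanillate ester. Key disconnection: ring A from a trans-hydrindanone by inserting C4 into the C5–C3 bond (cyclopropanation of the silyl enol ether, then oxidative cleavage of the shared bond).
3. Six-membered carbocycle: C2–C3 bond by intramolecular alkylation of the C5 ethyl-ketone enolate with a C2 iodide; the ethyl ketone is unmasked from a but-1-en-2-yl group by ozonolysis.
4. On ring B: C9–isopropyl by organocerium addition, the C1 carbinol by chelation-controlled reduction, C10–C1 by aldol of a regiodefined enolate with chloroacetaldehyde, and the C6 quaternary centre by catalytic asymmetric conjugate addition to 3-methylcyclopent-2-en-1-one.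
5. Order of rings: ring B is present in the starting enone, the six-membered carbocycle is closed in step 9, and ring A arises from it by ring expansion in step 11.

Key step: step 11

**Remarks**

- Labels: the atom labels C1–C10 above are used for every intermediate; α is the face of the C6 methyl group, β the face of H-10.
- Assumption: the antipode of the chiral NHC ligand in step 1 is taken to be the one that gives the (S) configuration at C6; the sense of induction has to be confirmed on the first silyl enol ether, and the other antipode used if needed.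
- Assumption: chloroacetaldehyde is used as the anhydrous monomer, freshly distilled from the commercial aqueous solution.

**Route**

Step 1
Reactants: 1 3-methylcyclopent-2-en-1-one; 2 but-1-yne
Product: 5 {[(3S)-3-(but-1-en-2-yl)-3-methylcyclopent-1-en-1-yl]oxy}trimethylsilane, via alkenylalane 3 (not isolated), via aluminium enolate 4 (not isolated)
Conditions: 2, iBu2AlH, Ni(dppp)Cl2 (3 mol %), THF, 0 → 22 °C; then 1, Cu(OTf)2 (5 mol %), chiral sulfonate-bearing imidazolinium salt (NHC precursor, 5 mol %), −78 → −15 °C; then Me3SiOTf, −78 → 0 °C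
Reagents that add atoms: trimethylsilyl trifluoromethanesulfonate, C[Si](C)(C)OS(=O)(=O)C(F)(F)F
Why: Nickel-catalysed hydroalumination places aluminium on the internal alkyne carbon, the resulting 1,1-disubstituted alkenylalane undergoes copper–NHC-catalysed asymmetric conjugate addition to the β-methyl enone so that the catalyst sets the C6 quaternary centre (methyl α, alkenyl β), and O-silylation of the aluminium enolate stores the C9=C10 enolate regiochemistry that deprotonation of the ketone could never give.

Step 2
Reactants: 5 {[(3S)-3-(but-1-en-2-yl)-3-methylcyclopent-1-en-1-yl]oxy}trimethylsilane; 6 chloroacetaldehyde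
Product: 8 (2S,3S)-3-(but-1-en-2-yl)-2-(2-chloro-1-hydroxyethyl)-3-methylcyclopentan-1-one as both C1 epimers, via lithium enolate 7 (not isolated)
Conditions: MeLi, THF, 0 → 23 °C; then 6, −78 °C; then AcOH, −78 °C
Reagents that add atoms: none
Why: Methyllithium cleaves the silyl enol ether to the regiodefined lithium enolate, and its aldol addition takes place on the α face of C10, anti to the bulkier but-1-en-2-yl group on C6, which puts the C1 chain trans to C5 as the later trans ring fusion requires, while the C1 carbinol configuration is left open because step 4 erases it.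

Step 3
Reactants: 8 (2S,3S)-3-(but-1-en-2-yl)-2-(2-chloro-1-hydroxyethyl)-3-methylcyclopentan-1-one (both C1 epimers)
Product: 9 ring-B cyclopentanol with 6α-methyl, 6β-(but-1-en-2-yl), 9α-hydroxy, 9β-isopropyl and 10α-CH(OH)CH2Cl (both C1 epimers)
Conditions: iPrMgCl, CeCl3 (anhydrous), THF, −78 → −40 °C
Reagents that add atoms: isopropylmagnesium chloride, CC(C)[Mg]Cl
Why: Organocerium 1,2-addition suppresses enolisation and reduction of the hindered ketone, and the metal-chelated α side chain on C10 sends the isopropyl group to the β face of C9, so that the new tertiary hydroxyl is α and cis to that side chain.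

Step 4
Reactants: 9 ring-B cyclopentanol with 10α-CH(OH)CH2Cl side chain (both C1 epimers)
Product: 10 α-chloro ketone (10α-C(=O)CH2Cl, 9α-hydroxy, 9β-isopropyl, 6α-methyl, 6β-butenyl)
Conditions: Dess–Martin periodinane, CH2Cl2, 0 → 23 °C
Reagents that add atoms: none
Why: Dess–Martin oxidation converts both C1 epimers of the secondary chlorohydrin into one α-chloro ketone and leaves the tertiary C9 hydroxyl, which cannot be oxidised, untouched.

Step 5
Reactants: 10 α-chloro ketone
Product: 11 chlorohydrin diol, single C1 epimer (O-1 syn to O-9, the C1 configuration of the target)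
Conditions: Zn(BH4)2, Et2O, −40 → −20 °C
Reagents that add atoms: none
Why: Chelation-controlled borohydride reduction of a β-hydroxy ketone: zinc bridges O-9 and the C1 carbonyl in a six-membered chelate cis-fused to the cyclopentane, and external hydride adds to the chelate face that carries H-10, away from the quaternary C6 and its α-methyl group, which sets C1 with O-1 syn to O-9 as in the target.

Step 6
Reactants: 11 chlorohydrin diol
Product: 13 1-O-TBS 9-O-TES bis-silyl ether of 11, via 1-O-TBS ether 12 (not isolated)
Conditions: tBuMe2SiOTf, 2,6-lutidine, CH2Cl2, −78 → −20 °C; then Et3SiOTf, −20 → 23 °C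
Reagents that add atoms: tert-butyldimethylsilyl trifluoromethanesulfonate, CC(C)(C)[Si](C)(C)OS(=O)(=O)C(F)(F)F; triethylsilyl trifluoromethanesulfonate, CC[Si](CC)(CC)OS(=O)(=O)C(F)(F)F
Why: Silylation with silyl triflates in two stages exploits steric differentiation, the secondary C1 hydroxyl taking the tert-butyldimethylsilyl group at low temperature and the much more hindered tertiary C9 hydroxyl needing the smaller triethylsilyl triflate at room temperature.

Step 7
Reactants: 13 1-O-TBS 9-O-TES bis-silyl ether
Product: 15 ethyl ketone (C5=O on C6) bearing 1-O-TBS 9-O-TES and C2–Cl, via ozonide 14 (not isolated)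
Conditions: O3, CH2Cl2, −78 °C; then PPh3, −78 → 23 °C
Reagents that add atoms: ozone, [O-][O+]=O
Why: Ozonolysis with reductive work-up cleaves the only C=C bond of the molecule, the 1,1-disubstituted alkene at C5, to the ethyl ketone without affecting the silyl ethers or the alkyl chloride.

Step 8
Reactants: 15 ethyl ketone with C2–Cl
Product: 16 ethyl ketone with C2–I
Conditions: NaI, NaHCO3, 2-butanone, 80 °C
Reagents that add atoms: sodium iodide, [Na+].[I-]
Why: Finkelstein exchange, driven by precipitation of NaCl, converts the sluggish β-silyloxy primary chloride into the iodide needed for enolate alkylation at low temperature.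

Step 9
Reactants: 16 ethyl ketone with C2–I
Product: 18 trans-hydrindan-5-one (1α-OTBS; 3-methyl as both epimers; 6α-methyl; 9α-OTES; 9β-isopropyl; 10β-H), via lithium enolate 17 (not isolated)
Conditions: LiN(iPr)2, THF, −78 → 0 °C
Reagents that add atoms: none
Why: Because C6 is quaternary the ketone can enolise only at C3, and this lithium enolate closes the six-membered ring by intramolecular C-alkylation at the primary iodide C2 (6-(enolendo)-exo-tet), the trans ring fusion following from the trans arrangement of the two chains on ring B and the new C3 centre being of no consequence since step 10 makes it trigonal.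

Step 10
Reactants: 18 trans-hydrindan-5-one
Product: 20 C5=C3 trimethylsilyl enol ether of 18, via lithium enolate 19 (not isolated)
Conditions: LiN(iPr)2, THF, −78 → 0 °C; then Me3SiCl, Et3N, −78 → 0 °C
Reagents that add atoms: chlorotrimethylsilane, C[Si](C)(C)Cl
Why: Deprotonation can occur only at C3, so O-silylation of the lithium enolate gives the tetrasubstituted C5=C3 trimethylsilyl enol ether as a single regioisomer.

Step 11
Reactants: 20 C5=C3 trimethylsilyl enol ether of the trans-hydrindanone
Product: 23 ring-A enone 1-O-TBS 9-O-TES bis-silyl ether, via siloxycyclopropane 21 (not isolated), via β-chloro ketone 22 (not isolated)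
Conditions: Et2Zn, CH2I2, CH2Cl2, 0 → 23 °C; then FeCl3, pyridine, DMF, 0 °C; then NaOAc, MeOH, 60 °C
Reagents that add atoms: diiodomethane, ICI
Why: The zinc carbenoid EtZnCH2I adds to the electron-rich C5=C3 enol ether (Furukawa-modified Simmons–Smith cyclopropanation) to give siloxycyclopropane 21; FeCl3 (trivalent iron) then exchanges for silicon at O-5 and oxidises the cyclopropanolate by one electron, β-scission of the internal C5–C3 bond gives the C5 ketone and the tertiary C3 radical, chlorine transfer from a second FeCl3 gives β-chloro ketone 22, and NaOAc removes HCl by E1cB elimination through the C4 enolate. The closest known reaction type is the FeCl3-mediated ring enlargement of 1-siloxybicyclo[n.1.0]alkanes to cycloalk-2-enones, which is documented for 2-methyl-substituted enol ethers that give 3-methylcycloalk-2-enones. Ring A is closed by one-carbon ring expansion and not by cyclisation: C4 enters by [2+1] addition (bonds C3–C4 and C4–C5) and the C3–C5 bond shared by the two small rings is broken, so the six-membered ring becomes the seven-membered one while the C6–C10 trans fusion is never touched. No stereocentre is created, since both cyclopropane stereocentres are transient and C3 ends trigonal, so either face of carbenoid attack converges on 23. The selectivity needed is cleavage of the internal and not the external cyclopropane bond, secured by the tertiary methyl-bearing C3 radical being far more stable than a primary CH2 radical, together with a single enol ether regioisomer, secured by the quaternary C6, and conjugated C3=C4 elimination, secured by the acidity of the C4 hydrogens next to the ketone. Pyridine-buffered DMF tempers the Lewis acidity of FeCl3 so that the silyl ethers at O-1 and O-9 should survive, and their partial loss would be harmless because step 12 removes both.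

Step 12
Reactants: 23 ring-A enone bis-silyl ether
Product: 24 diol enone (1α-OH, 9α-OH)
Conditions: HF·pyridine, pyridine, THF, 0 → 23 °C
Reagents that add atoms: none
Why: Pyridine-buffered HF·pyridine cleaves both silyl ethers by fluoride attack at silicon without dehydrating the tertiary alcohol or touching the enone.

Step 13
Reactants: 25 vanillic acid
Product: 26 prop-2-en-1-yl 3-methoxy-4-(prop-2-en-1-yloxy)benzoate
Conditions: allyl bromide, K2CO3, DMF, 50 °C
Reagents that add atoms: allyl bromide, C=CCBr
Why: Williamson-type O-alkylation with allyl bromide converts the phenoxide into the allyl ether and, unavoidably, the carboxylate into the allyl ester.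

Step 14
Reactants: 26 prop-2-en-1-yl 3-methoxy-4-(prop-2-en-1-yloxy)benzoate
Product: 27 3-methoxy-4-(prop-2-en-1-yloxy)benzoic acid
Conditions: LiOH, THF/MeOH/H2O, 23 °C; then HCl (aq)
Reagents that add atoms: lithium hydroxide, [Li+].[OH-]
Why: Saponification cleaves the allyl ester, while the allyl aryl ether is inert to hydroxide.

Step 15
Reactants: 24 diol enone; 27 3-methoxy-4-(prop-2-en-1-yloxy)benzoic acid
Product: 28 1-O-[3-methoxy-4-(prop-2-en-1-yloxy)benzoyl] ester of 24
Conditions: DCC, DMAP (1 equiv), CH2Cl2, 23 → 40 °C
Reagents that add atoms: none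
Why: Steglich esterification acylates the secondary C1 hydroxyl without breaking the C1–O bond, so the configuration is retained, and the tertiary C9 hydroxyl is too hindered to compete.

Step 16
Reactants: 28 1-O-[3-methoxy-4-(prop-2-en-1-yloxy)benzoyl] ester
Product: 29 (3R,3aS,4R,8aS)-3-hydroxy-6,8a-dimethyl-8-oxo-3-(propan-2-yl)-1,2,3,3a,4,5,8,8a-octahydroazulen-4-yl 4-hydroxy-3-methoxybenzoate (target)
Conditions: Pd(PPh3)4 (5 mol %), morpholine, THF, 23 °C
Reagents that add atoms: none
Why: Zerovalent palladium ionises the allyl aryl ether to a π-allyl complex that morpholine intercepts (Tsuji–Trost deallylation), which frees the phenol under neutral conditions that spare the benzoate, the enone and the tertiary alcohol.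

**Compound list**

1 | 3-methylcyclopent-2-en-1-one | CC1=CC(=O)CC1 | starting material
2 | but-1-yne | CCC#C | starting material
3 | (but-1-en-2-yl)bis(2-methylpropyl)aluminium | C=C(CC)[Al](CC(C)C)CC(C)C | intermediate (not isolated)
4 | diisobutylaluminium (3S)-3-(but-1-en-2-yl)-3-methylcyclopent-1-en-1-olate (C9=C10 enolate) | C=C(CC)[C@@]1(C)CCC(=C1)O[Al](CC(C)C)CC(C)C | intermediate (not isolated)
5 | {[(3S)-3-(but-1-en-2-yl)-3-methylcyclopent-1-en-1-yl]oxy}trimethylsilane | C=C(CC)[C@@]1(C)CCC(=C1)O[Si](C)(C)C | intermediate
6 | chloroacetaldehyde | O=CCCl | starting material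
7 | lithium (3S)-3-(but-1-en-2-yl)-3-methylcyclopent-1-en-1-olate | C=C(CC)[C@@]1(C)CCC(=C1)O[Li] | intermediate (not isolated)
8 | (2S,3S)-3-(but-1-en-2-yl)-2-(2-chloro-1-hydroxyethyl)-3-methylcyclopentan-1-one (C9 ketone; 6α-methyl, 6β-butenyl, 10α side chain; both C1 epimers) | OC(CCl)[C@@H]1[C@@](C)(C(=C)CC)CCC1=O | intermediate
9 | ring-B cyclopentanol: 6α-methyl, 6β-(but-1-en-2-yl), 9α-hydroxy, 9β-isopropyl, 10β-H, 10α-CH(OH)CH2Cl (both C1 epimers) | OC(CCl)[C@@H]1[C@@](C)(C(=C)CC)CC[C@@]1(O)C(C)C | intermediate
10 | α-chloro ketone: as 9 with 10α-C(=O)CH2Cl | O=C(CCl)[C@@H]1[C@@](C)(C(=C)CC)CC[C@@]1(O)C(C)C | intermediate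
11 | chlorohydrin diol: as 9, single C1 epimer with O-1 syn to O-9 | O[C@H](CCl)[C@@H]1[C@@](C)(C(=C)CC)CC[C@@]1(O)C(C)C | intermediate
12 | 1-O-tert-butyldimethylsilyl ether of 11 (9-OH free) | CC(C)(C)[Si](C)(C)O[C@H](CCl)[C@@H]1[C@@](C)(C(=C)CC)CC[C@@]1(O)C(C)C | intermediate (not isolated)
13 | 1-O-tert-butyldimethylsilyl, 9-O-triethylsilyl ether of 11 | CC(C)(C)[Si](C)(C)O[C@H](CCl)[C@@H]1[C@@](C)(C(=C)CC)CC[C@@]1(O[Si](CC)(CC)CC)C(C)C | intermediate
14 | ozonide of 13 (3-ethyl-1,2,4-trioxolan-3-yl group on C6) | CC(C)(C)[Si](C)(C)O[C@H](CCl)[C@@H]1[C@@](C)(C2(CC)OCOO2)CC[C@@]1(O[Si](CC)(CC)CC)C(C)C | intermediate (not isolated)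
15 | ethyl ketone: 6β-propanoyl (C5=O), 6α-methyl, 10α-CH(OTBS)CH2Cl, 9α-OTES, 9β-isopropyl | CC(C)(C)[Si](C)(C)O[C@H](CCl)[C@@H]1[C@@](C)(C(=O)CC)CC[C@@]1(O[Si](CC)(CC)CC)C(C)C | intermediate
16 | iodide: as 15 with C2–I | CC(C)(C)[Si](C)(C)O[C@H](CI)[C@@H]1[C@@](C)(C(=O)CC)CC[C@@]1(O[Si](CC)(CC)CC)C(C)C | intermediate
17 | lithium C5=C3 enolate of 16 | CC(C)(C)[Si](C)(C)O[C@H](CI)[C@@H]1[C@@](C)(C(O[Li])=CC)CC[C@@]1(O[Si](CC)(CC)CC)C(C)C | intermediate (not isolated)
18 | trans-hydrindan-5-one (six-membered ring C1, C2, C3, C5, C6, C10): 1α-OTBS, 3-methyl (both epimers), 6α-methyl, 9α-OTES, 9β-isopropyl, 10β-H | CC(C)(C)[Si](C)(C)O[C@@H]1CC(C)C(=O)[C@@]2(C)CC[C@@](O[Si](CC)(CC)CC)(C(C)C)[C@H]12 | intermediate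
19 | lithium C5=C3 enolate of 18 | CC(C)(C)[Si](C)(C)O[C@@H]1CC(C)=C(O[Li])[C@@]2(C)CC[C@@](O[Si](CC)(CC)CC)(C(C)C)[C@H]12 | intermediate (not isolated)
20 | C5=C3 trimethylsilyl enol ether of 18 (key-step precursor) | CC(C)(C)[Si](C)(C)O[C@@H]1CC(C)=C(O[Si](C)(C)C)[C@@]2(C)CC[C@@](O[Si](CC)(CC)CC)(C(C)C)[C@H]12 | intermediate
21 | siloxycyclopropane: C4 bridging C3 (methyl) and C5 (OTMS) of 20 | CC(C)(C)[Si](C)(C)O[C@@H]1CC2(C)CC2(O[Si](C)(C)C)[C@@]3(C)CC[C@@](O[Si](CC)(CC)CC)(C(C)C)[C@H]13 | intermediate (not isolated)
22 | β-chloro ketone: ring A with C5=O, C4H2, C3(Cl)(CH3) | CC(C)(C)[Si](C)(C)O[C@@H]1CC(C)(Cl)CC(=O)[C@@]2(C)CC[C@@](O[Si](CC)(CC)CC)(C(C)C)[C@H]12 | intermediate (not isolated)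
23 | ring-A enone bis-silyl ether: C5=O, C3=C4, 3-methyl, 1α-OTBS, 6α-methyl, 9α-OTES, 9β-isopropyl, 10β-H (key-step product) | CC(C)(C)[Si](C)(C)O[C@@H]1CC(C)=CC(=O)[C@@]2(C)CC[C@@](O[Si](CC)(CC)CC)(C(C)C)[C@H]12 | intermediate
24 | diol enone: as 23 with 1α-OH and 9α-OH | O[C@@H]1CC(C)=CC(=O)[C@@]2(C)CC[C@@](O)(C(C)C)[C@H]12 | intermediate
25 | vanillic acid (4-hydroxy-3-methoxybenzoic acid) | COc1cc(C(=O)O)ccc1O | starting material
26 | prop-2-en-1-yl 3-methoxy-4-(prop-2-en-1-yloxy)benzoate | C=CCOC(=O)c1ccc(OCC=C)c(OC)c1 | intermediate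
27 | 3-methoxy-4-(prop-2-en-1-yloxy)benzoic acid | C=CCOc1ccc(C(=O)O)cc1OC | intermediate
28 | 1-O-[3-methoxy-4-(prop-2-en-1-yloxy)benzoyl] ester of 24 | C=CCOc1ccc(C(=O)O[C@@H]2CC(C)=CC(=O)[C@@]3(C)CC[C@@](O)(C(C)C)[C@H]23)cc1OC | intermediate
29 | (3R,3aS,4R,8aS)-3-hydroxy-6,8a-dimethyl-8-oxo-3-(propan-2-yl)-1,2,3,3a,4,5,8,8a-octahydroazulen-4-yl 4-hydroxy-3-methoxybenzoate (CNP0136950.1) | COc1cc(C(=O)O[C@@H]2CC(C)=CC(=O)[C@@]3(C)CC[C@@](O)(C(C)C)[C@H]23)ccc1O | target

**Step count**

Total step count: 16. Longest linear sequence: 14 steps (steps 1–12, 15 and 16); steps 13 and 14 form the side branch to acid 27.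

**Steps most likely to fail**

1. Step 11. Cyclopropanation of the tetrasubstituted enol ether, which is flanked by the quaternary C6, may stall, and the enol ether may hydrolyse back to 18 during the long exposure to zinc iodide. In the iron step the Lewis acid may strip the silyl ethers or ionise the tertiary C9–O bond before the oxidation is complete. The fallback sets out from 18 and returns at 23. Homologation of ketone 18 with Me3SiCHN2 and Me3Al in CH2Cl2, in which the less substituted α-carbon C3 migrates, would give the α-trimethylsilyl cycloheptanone F1. K2CO3 in MeOH would remove the C-silyl group to give the saturated ring-A ketone F2. LiN(iPr)2 and then Me3SiCl would give the C5=C4 trimethylsilyl enol ether F3, since C4 is the only enolisable position. Saegusa–Ito oxidation with Pd(OAc)2 in MeCN would then give enone 23.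

2. Step 1. The hydroalumination may give some linear alkenylalane or deprotonate the alkyne, so that the wrong group is transferred. The conjugate addition to the five-membered enone may be slow or insufficiently enantioselective with this α-branched alkenyl group, and O-silylation of the aluminium enolate may be incomplete. The fallback sets out from 1 and returns at 5, and replaces the aluminium manifold by a magnesium one. But-1-en-2-ylmagnesium bromide F4, made from commercial 2-bromobut-1-ene and magnesium in THF, would be added to 1 with Cu(OTf)2 and a C2-symmetric chiral imidazolinium (NHC) ligand in Et2O at −30 °C. The magnesium enolate F5 would be silylated in the same flask with Me3SiCl/Et3N to give 5.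

3. Step 5. Hydride delivery may lose facial selectivity, because the β-isopropyl group on C9 flanks the face that has to be attacked and a non-chelated pathway may compete. The resulting C1 epimers would then be carried through steps 6–9. The fallback sets out from 18 obtained as a C1-epimer mixture and returns at 18 as a single epimer, setting C1 on the rigid bicycle instead. HF·pyridine would remove both silyl groups to give the diol ketone F6. Dess–Martin oxidation of the secondary alcohol would give the C1,C5-dione F7. Li(sBu)3BH in THF at −78 °C would reduce only the C1 carbonyl, since the C5 carbonyl lies between the quaternary C6 and C3. Attack would come from the β face because the axial C6 methyl group blocks the α face, giving the 1α-alcohol F8. Silylation as in step 6, through the mono-silyl ether F9, would return 18.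

**Further compounds**

F1 | step 11 | α-trimethylsilyl cycloheptanone: ring A with C5=O, C4H(SiMe3), C3H(CH3), 1α-OTBS, 9α-OTES | CC(C)(C)[Si](C)(C)O[C@@H]1CC(C)C([Si](C)(C)C)C(=O)[C@@]2(C)CC[C@@](O[Si](CC)(CC)CC)(C(C)C)[C@H]12
F2 | step 11 | saturated ring-A ketone: C5=O, C4H2, C3H(CH3), 1α-OTBS, 9α-OTES | CC(C)(C)[Si](C)(C)O[C@@H]1CC(C)CC(=O)[C@@]2(C)CC[C@@](O[Si](CC)(CC)CC)(C(C)C)[C@H]12
F3 | step 11 | C5=C4 trimethylsilyl enol ether of F2 | CC(C)(C)[Si](C)(C)O[C@@H]1CC(C)C=C(O[Si](C)(C)C)[C@@]2(C)CC[C@@](O[Si](CC)(CC)CC)(C(C)C)[C@H]12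
F4 | step 1 | but-1-en-2-ylmagnesium bromide | C=C(CC)[Mg]Br
F5 | step 1 | bromomagnesium (3S)-3-(but-1-en-2-yl)-3-methylcyclopent-1-en-1-olate | C=C(CC)[C@@]1(C)CCC(=C1)O[Mg]Br
F6 | step 5 | diol ketone: trans-hydrindan-5-one with 1-OH (both epimers) and 9α-OH | OC1CC(C)C(=O)[C@@]2(C)CC[C@@](O)(C(C)C)[C@H]12
F7 | step 5 | C1,C5-dione with 9α-OH | O=C1CC(C)C(=O)[C@@]2(C)CC[C@@](O)(C(C)C)[C@H]12
F8 | step 5 | 1α-hydroxy trans-hydrindan-5-one with 9α-OH | O[C@@H]1CC(C)C(=O)[C@@]2(C)CC[C@@](O)(C(C)C)[C@H]12
F9 | step 5 | 1α-O-tert-butyldimethylsilyl ether of F8 | CC(C)(C)[Si](C)(C)O[C@@H]1CC(C)C(=O)[C@@]2(C)CC[C@@](O)(C(C)C)[C@H]12
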